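**Plan**

1. Retrosynthesis: the two MOM ethers are cut first, then the C-2–aryl bond between ring C and ring B. This leads back to a 5,7-dioxygenated 6,8-diprenylchromone and (2,2-dimethyl-2H-chromen-6-yl)boronic acid. The chromone is cut at C-2 (one carbon from DMF dimethyl acetal) and at the two aryl–prenyl bonds, back to 2,4,6-trihydroxyacetophenone.
2. In the boronic acid, the dimethylpyran ring (ring D) is cut at the bond between the alkene carbon C-3 and the quaternary carbon C-2. The C–B bond, the alkyne carbon and the O–isopropyl bond are then cut, back to 5-bromosalicylaldehyde.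
3. Enabling feature: in ring D the quaternary C-2 carries the ring oxygen O-1 and two methyl groups, so it is the methine carbon of an aryl isopropyl ether in disguise. Its C–H bond is hydridic and lies 1,5 to the inner carbon (C-4) of an ortho ethynyl group, and C-3=C-4 is that alkyne after hydride uptake. The chromene is therefore an isomer of 4-bromo-2-ethynyl-1-isopropoxybenzene, and ring D, its quaternary carbon and its cis alkene arise in one redox-neutral cycloisomerisation with no helper group.
4. Forward: ring D is closed first on the bromoarene and the bromide becomes the boronic acid. Separately, ring A is diprenylated, bis-MOM-protected and annulated to the chromone (ring C at the enone level). The halves are joined by asymmetric 1,4-addition and the MOM groups are removed.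
5. Stereochemistry: the only stereocentre, C-2 (S), is set by the chiral bisphosphine–rhodium catalyst in the 1,4-addition and is not exposed to base afterwards.

Key step: step 3

Assumption: by analogy with (S)-biaryl bisphosphine–rhodium aryl additions to cyclic enones, the (S)-ligand is taken to deliver the aryl group to the face of C-2 that gives the 2S product. The sense is to be checked on the first sample, and the (R)-ligand is used instead if the check demands it.

**Route**

Step 1
Reactants: 1 5-bromo-2-hydroxybenzaldehyde
Product: 2 5-bromo-2-(propan-2-yloxy)benzaldehyde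
Conditions: 2-bromopropane (1.5 equiv), K2CO3, DMF, 60 °C
Reagents that add atoms: 2-bromopropane CC(C)Br
Why: Williamson ether synthesis, in which the acidic phenol (ortho-formyl, para-bromo) is O-alkylated as its potassium salt in a dipolar aprotic solvent and the excess of secondary bromide covers loss to elimination.

Step 2
Reactants: 2 5-bromo-2-(propan-2-yloxy)benzaldehyde
Product: 3 4-bromo-2-ethynyl-1-(propan-2-yloxy)benzene
Conditions: dimethyl (1-diazo-2-oxopropyl)phosphonate (1.3 equiv), K2CO3, MeOH, 0 °C to rt
Reagents that add atoms: dimethyl (1-diazo-2-oxopropyl)phosphonate CC(=O)C(=[N+]=[N-])P(=O)(OC)OC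
Why: Seyferth–Gilbert homologation in the Ohira–Bestmann variant, in which methanolysis of the acetyl group releases the diazomethylphosphonate anion that turns the non-enolisable aryl aldehyde into the terminal alkyne without touching the aryl bromide or the ether.

Step 3
Reactants: 3 4-bromo-2-ethynyl-1-(propan-2-yloxy)benzene
Product: 5 6-bromo-2,2-dimethyl-2H-chromene, via alkenylplatinum oxocarbenium zwitterion 4 (not isolated)
Conditions: PtI4 (10 mol%), dry MeCN, 100 °C, sealed tube
Reagents that add atoms: none
Why: Proposed new method: platinum tetraiodide binds the terminal alkyne as a π-acid and places positive charge on the inner alkyne carbon (attached to the arene, ortho to the donor oxygen); the methine hydrogen of the isopropyl ether is delivered to that carbon as hydride through a six-membered transition state (1,5-shift), which gives zwitterion 4, a (Z)-2-arylethenylplatinum unit next to an O-aryl dimethyloxocarbenium ion, and the platinum-bearing carbon then attacks the oxocarbenium carbon with loss of the metal, forming the bond between the alkene CH and the carbon that carries the two methyl groups. The closest known reaction types are the platinum tetraiodide- and cationic gold-catalysed hydride-shift hydroalkylation of terminal alkynes by aliphatic ether C–H bonds and the Lewis acid-catalysed 1,5-hydride shift/cyclisation of ortho-vinylaryl alkyl ethers to chromans; an aryl isopropyl ether donor combined with an unactivated ortho-ethynyl acceptor is the untested part. Ring D closes in a 6-endo-dig sense with respect to the alkyne (both alkyne carbons end in the ring), the bond-forming act being a 6-endo-trig attack on the C=O+ unit, and no stereocentre is formed. The step needs hydride transfer to outrun 5-endo attack of the ether oxygen on the alkyne (benzofuran formation with loss of the isopropyl group), which the unsubstituted alkyne terminus should secure because activation puts the charge on the aryl-bearing carbon that the hydride, but not the oxygen, can reach. It also needs closure at the metal-bearing carbon (six-membered ring) and not at the benzylic vinyl carbon (3-methylene-2,3-dihydrobenzofuran), which should be secured because the former is an in-plane ipso substitution that gives the conjugated neutral chromene and frees the catalyst, whereas the latter must twist the styrene out of conjugation and leaves an unstabilised platinum carbene. The tertiary C–H bond between oxygen and two methyl groups is the only hydridic C–H within reach, dry conditions keep the oxocarbenium ion from hydrolysis to phenol and acetone, and the aryl bromide is inert to the catalyst and serves as the handle for step 4.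

Step 4
Reactants: 5 6-bromo-2,2-dimethyl-2H-chromene
Product: 8 (2,2-dimethyl-2H-chromen-6-yl)boronic acid, via aryllithium 6 (not isolated), via lithium aryltriisopropoxyborate 7 (not isolated)
Conditions: n-BuLi (1.05 equiv), THF, −78 °C; B(Oi-Pr)3, −78 °C to rt; 1 M aq. HCl, 0 °C
Reagents that add atoms: triisopropyl borate CC(C)OB(OC(C)C)OC(C)C; water O
Why: Bromine–lithium exchange followed by borate trapping and hydrolysis, where the exchange is fast at −78 °C, the chromene carries no acidic or electrophilic site, and brief cold dilute acid should leave the enol-ether-like ring D intact.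

Step 5
Reactants: 9 1-(2,4,6-trihydroxyphenyl)ethan-1-one
Product: 10 1-[2,4,6-trihydroxy-3,5-bis(3-methylbut-2-en-1-yl)phenyl]ethan-1-one
Conditions: prenyl bromide (2.1 equiv), 10% aq. KOH, 0 °C
Reagents that add atoms: 1-bromo-3-methylbut-2-ene CC(C)=CCBr
Why: C-alkylation of an acylphloroglucinol polyanion, in which water hydrogen-bonds the phenoxide oxygens so that the soft allylic bromide is attacked (SN2, prenyl kept linear) by C-3 and C-5, the only free ring carbons.

Step 6
Reactants: 10 1-[2,4,6-trihydroxy-3,5-bis(3-methylbut-2-en-1-yl)phenyl]ethan-1-one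
Product: 11 1-[2-hydroxy-4,6-bis(methoxymethoxy)-3,5-bis(3-methylbut-2-en-1-yl)phenyl]ethan-1-one
Conditions: MOMCl (2.2 equiv), i-Pr2NEt, CH2Cl2, 0 °C to rt
Reagents that add atoms: chloromethyl methyl ether COCCl
Why: O-alkylation to MOM ethers, which should stop after the para hydroxyl and one ortho hydroxyl are capped because the last hydroxyl is locked in a hydrogen bond to the acetyl group and stays free for ring C.

Step 7
Reactants: 11 1-[2-hydroxy-4,6-bis(methoxymethoxy)-3,5-bis(3-methylbut-2-en-1-yl)phenyl]ethan-1-one
Product: 13 5,7-bis(methoxymethoxy)-6,8-bis(3-methylbut-2-en-1-yl)-4H-chromen-4-one, via enaminone 12 (not isolated)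
Conditions: DMF-DMA (3 equiv), toluene, 90 °C; evaporate; AcOH, 60 °C
Reagents that add atoms: N,N-dimethylformamide dimethyl acetal COC(OC)N(C)C
Why: Enaminone chromone synthesis, in which condensation at the acetyl methyl group gives the (E)-enaminone and the chelated phenol then adds to its β-carbon under weak acid with expulsion of dimethylamine (6-endo-trig addition–elimination), conditions that the MOM ethers and prenyl groups should tolerate.

Step 8
Reactants: 13 5,7-bis(methoxymethoxy)-6,8-bis(3-methylbut-2-en-1-yl)-4H-chromen-4-one; 8 (2,2-dimethyl-2H-chromen-6-yl)boronic acid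
Product: 14 (2S)-2-(2,2-dimethyl-2H-chromen-6-yl)-5,7-bis(methoxymethoxy)-6,8-bis(3-methylbut-2-en-1-yl)-2,3-dihydro-4H-chromen-4-one
Conditions: boronic acid 8 (2 equiv), [RhCl(C2H4)2]2 (2.5 mol%), (S)-6,6'-dimethoxy-2,2'-bis[bis(3,4,5-trifluorophenyl)phosphino]-1,1'-biphenyl (5.5 mol%), KOH (10 mol%), toluene/H2O 10:1, 25 °C
Reagents that add atoms: none
Why: Rhodium-catalysed asymmetric 1,4-addition of an arylboronic acid to a chromone (Hayashi–Miyaura reaction), in which the chiral bisphosphine pocket of the aryl–rhodium species selects one face of C-2 for insertion and so sets the S centre, protonolysis by water closes the cycle at a temperature and base load low enough to avoid ring opening by β-aryloxide elimination, and the trisubstituted prenyl alkenes and the cyclic styrene of ring D are not acceptors.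

Step 9
Reactants: 14 (2S)-2-(2,2-dimethyl-2H-chromen-6-yl)-5,7-bis(methoxymethoxy)-6,8-bis(3-methylbut-2-en-1-yl)-2,3-dihydro-4H-chromen-4-one
Product: 15 (2S)-2-(2,2-dimethyl-2H-chromen-6-yl)-5,7-dihydroxy-6,8-bis(3-methylbut-2-en-1-yl)-2,3-dihydro-4H-chromen-4-one
Conditions: conc. HCl (cat.), MeOH, 40 °C
Reagents that add atoms: none
Why: Acid-catalysed acetal exchange (MOM ether cleavage to dimethoxymethane), which should be selective because the aryl MOM acetals ionise far more readily than the prenyl alkenes or the chromene ether are protonated, while the acidic medium does not open ring C and the C-2 configuration is kept.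

**Compound list**

1 | 5-bromo-2-hydroxybenzaldehyde | O=Cc1cc(Br)ccc1O | starting material
2 | 5-bromo-2-(propan-2-yloxy)benzaldehyde | CC(C)Oc1ccc(Br)cc1C=O | intermediate
3 | 4-bromo-2-ethynyl-1-(propan-2-yloxy)benzene | CC(C)Oc1ccc(Br)cc1C#C | intermediate
4 | (Z)-2-[5-bromo-2-(propan-2-ylideneoxonio)phenyl]ethenyl-tetraiodoplatinate zwitterion (not isolated) | CC(C)=[O+]c1ccc(Br)cc1/C=C\[Pt-](I)(I)(I)I | intermediate
5 | 6-bromo-2,2-dimethyl-2H-chromene | CC1(C)C=Cc2cc(Br)ccc2O1 | intermediate
6 | (2,2-dimethyl-2H-chromen-6-yl)lithium (not isolated) | [Li]c1ccc2OC(C)(C)C=Cc2c1 | intermediate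
7 | lithium (2,2-dimethyl-2H-chromen-6-yl)tri(propan-2-yloxy)borate (not isolated) | [Li+].CC(C)O[B-](OC(C)C)(OC(C)C)c1ccc2OC(C)(C)C=Cc2c1 | intermediate
8 | (2,2-dimethyl-2H-chromen-6-yl)boronic acid | OB(O)c1ccc2OC(C)(C)C=Cc2c1 | intermediate
9 | 1-(2,4,6-trihydroxyphenyl)ethan-1-one | CC(=O)c1c(O)cc(O)cc1O | starting material
10 | 1-[2,4,6-trihydroxy-3,5-bis(3-methylbut-2-en-1-yl)phenyl]ethan-1-one | CC(=O)c1c(O)c(CC=C(C)C)c(O)c(CC=C(C)C)c1O | intermediate
11 | 1-[2-hydroxy-4,6-bis(methoxymethoxy)-3,5-bis(3-methylbut-2-en-1-yl)phenyl]ethan-1-one | CC(=O)c1c(O)c(CC=C(C)C)c(OCOC)c(CC=C(C)C)c1OCOC | intermediate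
12 | (E)-3-(dimethylamino)-1-[2-hydroxy-4,6-bis(methoxymethoxy)-3,5-bis(3-methylbut-2-en-1-yl)phenyl]prop-2-en-1-one (not isolated) | CN(C)/C=C/C(=O)c1c(O)c(CC=C(C)C)c(OCOC)c(CC=C(C)C)c1OCOC | intermediate
13 | 5,7-bis(methoxymethoxy)-6,8-bis(3-methylbut-2-en-1-yl)-4H-chromen-4-one | O=c1ccoc2c(CC=C(C)C)c(OCOC)c(CC=C(C)C)c(OCOC)c12 | intermediate
14 | (2S)-2-(2,2-dimethyl-2H-chromen-6-yl)-5,7-bis(methoxymethoxy)-6,8-bis(3-methylbut-2-en-1-yl)-2,3-dihydro-4H-chromen-4-one | CC(C)=CCc1c(OCOC)c(CC=C(C)C)c2c(c1OCOC)C(=O)C[C@@H](c1ccc3c(c1)C=CC(C)(C)O3)O2 | intermediate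
15 | (2S)-2-(2,2-dimethyl-2H-chromen-6-yl)-5,7-dihydroxy-6,8-bis(3-methylbut-2-en-1-yl)-2,3-dihydro-4H-chromen-4-one | CC(C)=CCc1c(O)c(CC=C(C)C)c2c(c1O)C(=O)C[C@@H](c1ccc3c(c1)C=CC(C)(C)O3)O2 | target

**Step count and risks**

Total step count: 9. Longest linear sequence: 6 steps (steps 1, 2, 3, 4, 8, 9).

Steps most likely to fail:

1. Step 3 (proposed new method). The hydride transfer from the aryl isopropyl ether may be too slow. In that case attack of the ether oxygen on the activated alkyne with loss of the isopropyl group, closure to the five-membered ring, or hydrolytic collapse of the oxocarbenium ion could take over. The fallback uses known chemistry and sets out from compound 1. Addition of 2-methylprop-1-enylmagnesium bromide (2.2 equiv, THF, 0 °C) to the aldehyde would give 4-bromo-2-(1-hydroxy-3-methylbut-2-en-1-yl)phenol F1. Heating in toluene with a trace of acid would dehydrate it to the ortho-quinone methide 4-bromo-6-(3-methylbut-2-en-1-ylidene)cyclohexa-2,4-dien-1-one F2, which should close by oxa-6π electrocyclisation. The fallback comes back to the route at compound 5, before step 4.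

2. Step 8. Insertion into the hindered, electron-rich chromone may be slow, facial selectivity may be poor, and ring opening of the intermediate enolate followed by non-selective reclosure would erode the enantiomeric purity. The fallback sets out from compound 5 and also uses compound 11. Bromine–lithium exchange (n-BuLi, THF, −78 °C) and quenching with DMF would give 2,2-dimethyl-2H-chromene-6-carbaldehyde F3. Claisen–Schmidt condensation with 11 (KOH, EtOH, rt) would give (E)-3-(2,2-dimethyl-2H-chromen-6-yl)-1-[2-hydroxy-4,6-bis(methoxymethoxy)-3,5-bis(3-methylbut-2-en-1-yl)phenyl]prop-2-en-1-one F4. Intramolecular oxa-Michael addition (NaOAc, EtOH, reflux) would give racemic 2-(2,2-dimethyl-2H-chromen-6-yl)-5,7-bis(methoxymethoxy)-6,8-bis(3-methylbut-2-en-1-yl)-2,3-dihydro-4H-chromen-4-one F5. Preparative HPLC on an amylose tris(3,5-dimethylphenylcarbamate) phase would separate the 2S enantiomer from the (2R)-enantiomer F6, which is discarded. The fallback comes back to the route at compound 14, before step 9.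

3. Step 5. Over-alkylation to geminal diprenyl cyclohexadienones, O-alkylation and incomplete alkylation may leave little of the 3,5-di-C-prenyl product. The fallback sets out from compound 9. Allyl bromide (2.1 equiv, K2CO3, acetone, reflux) would give 1-[2-hydroxy-4,6-bis(prop-2-en-1-yloxy)phenyl]ethan-1-one F7. Double aromatic Claisen rearrangement (N,N-diethylaniline, about 200 °C) should move both allyl groups to C-3 and C-5, with a Cope relay where both ortho positions are blocked, giving 1-[2,4,6-trihydroxy-3,5-bis(prop-2-en-1-yl)phenyl]ethan-1-one F8. Cross-metathesis with 2-methylbut-2-ene (second-generation Grubbs catalyst, RuCl2(=CHPh)(PCy3)(H2IMes), CH2Cl2, 40 °C) would convert both allyl groups into prenyl groups. The fallback comes back to the route at compound 10, before step 6.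

**Further compounds**

F1 | step 3 | 4-bromo-2-(1-hydroxy-3-methylbut-2-en-1-yl)phenol | CC(C)=CC(O)c1cc(Br)ccc1O
F2 | step 3 | 4-bromo-6-(3-methylbut-2-en-1-ylidene)cyclohexa-2,4-dien-1-one | CC(C)=CC=C1C=C(Br)C=CC1=O
F3 | step 8 | 2,2-dimethyl-2H-chromene-6-carbaldehyde | CC1(C)C=Cc2cc(C=O)ccc2O1
F4 | step 8 | (E)-3-(2,2-dimethyl-2H-chromen-6-yl)-1-[2-hydroxy-4,6-bis(methoxymethoxy)-3,5-bis(3-methylbut-2-en-1-yl)phenyl]prop-2-en-1-one | O=C(/C=C/c1ccc2OC(C)(C)C=Cc2c1)c1c(O)c(CC=C(C)C)c(OCOC)c(CC=C(C)C)c1OCOC
F5 | step 8 | racemic 2-(2,2-dimethyl-2H-chromen-6-yl)-5,7-bis(methoxymethoxy)-6,8-bis(3-methylbut-2-en-1-yl)-2,3-dihydro-4H-chromen-4-one | CC(C)=CCc1c(OCOC)c(CC=C(C)C)c2c(c1OCOC)C(=O)CC(c1ccc3c(c1)C=CC(C)(C)O3)O2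
F6 | step 8 | (2R)-2-(2,2-dimethyl-2H-chromen-6-yl)-5,7-bis(methoxymethoxy)-6,8-bis(3-methylbut-2-en-1-yl)-2,3-dihydro-4H-chromen-4-one | CC(C)=CCc1c(OCOC)c(CC=C(C)C)c2c(c1OCOC)C(=O)C[C@H](c1ccc3c(c1)C=CC(C)(C)O3)O2
F7 | step 5 | 1-[2-hydroxy-4,6-bis(prop-2-en-1-yloxy)phenyl]ethan-1-one | CC(=O)c1c(O)cc(OCC=C)cc1OCC=C
F8 | step 5 | 1-[2,4,6-trihydroxy-3,5-bis(prop-2-en-1-yl)phenyl]ethan-1-one | CC(=O)c1c(O)c(CC=C)c(O)c(CC=C)c1O
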